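The numbers in the tables were computed from invented constants; scatter was added.

The unit for the maple flask is the turnover, one target made for each free catalyst charged, so you divide c(target) by the free catalyst at the start.

| setting | alder | birch | ash | cedar | maple |
|---|---|---|---|---|---|
| starting material | 0.800 M | 0.480 M | 0.800 M | 0.800 M | 0.800 M |
| reagent | 2.00 M | 1.68 M | 2.00 M | 1.00 M | 2.00 M |
| free catalyst | 0.00400 M | 0.00400 M | 0.00200 M | 0.00400 M | 0.00400 M |
| time |  |  |  |  | 660 min |

| alder run: time / min | alder run: [target] / M | birch run: time / min | birch run: [target] / M | ash run: time / min | ash run: [target] / M | cedar run: time / min | cedar run: [target] / M |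
|---|---|---|---|---|---|---|---|
| 14 | 0.1092 | 14 | 0.0642 | 14 | 0.0682 | 14 | 0.0929 |
| 28 | 0.2044 | 28 | 0.1242 | 28 | 0.1286 | 28 | 0.1740 |
| 41 | 0.2714 | 41 | 0.1685 | 41 | 0.1793 | 41 | 0.2353 |
| 55 | 0.3290 | 55 | 0.2044 | 55 | 0.2232 | 55 | 0.2908 |
| 69 | 0.3739 | 69 | 0.2340 | 69 | 0.2636 | 69 | 0.3324 |
| 82 | 0.4031 | 82 | 0.2571 | 82 | 0.2913 | 82 | 0.3620 |
| 96 | 0.4362 | 96 | 0.2765 | 96 | 0.3187 | 96 | 0.3929 |
| 110 | 0.4556 | 110 | 0.2922 | 110 | 0.3418 | 110 | 0.4115 |

(each reading ± 0.002 M)

- Overall: starting material + reagent -> target, with free catalyst as catalyst.
- Constant volume, constant temperature.
- Bound and free are read together.
- An order is taken over about fifteen percent of the charge, up and down.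

- reaction order in [reagent] at the outset, round the charge of the alder run, defined at two percent of the starting material turned into target
- reaction order in [starting material] at the outset, round the charge of the alder run, defined at two percent of the starting material turned into target (one fixed amount of target, the same in the runs compared)
- the birch run starts with 0.320 M less of starting material and of reagent than the alder run, and with no target. Compared where both hold the same amount of starting material, once fifteen percent of what the birch run was charged with has turned into target, is the birch run faster, slower or alike (within a tenth)?
- target in the maple run at 660 min, as a share of the starting material charged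

- **In the flask now:** the maple flask has the charge of the alder flask. By 110 min the alder flask held c(target) = 0.4556 M, with about 0.344 M of starting material and about 1.54 M of reagent left, which makes 114 turnovers.
- **Its pace:** the alder flask made 0.00780 M min⁻¹ over its first 14 min, but only 0.00187 M min⁻¹ between 82 min and 110 min, so expect the maple flask to be making target slowly when you come.
- **The number to carry:** the ash flask, with half the free catalyst, stood at 171 turnovers at 110 min. This turnover count, target made per free catalyst charged, is higher than the alder flask's. Over the same late stretch the ash flask still gained 0.00180 M min⁻¹, about the pace of the alder flask.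
- **When you come at 660 min:** my own reckoning lets each free catalyst in the maple flask reach the ash count. That gives c(target) = 0.684 M, or 85.4 % of the charge, leaving about 0.116 M of starting material and about 1.32 M of reagent.
- **The forecast:** it gives 72 % (range 62 % to 88 %), lower than my figure, with orders 0.2 in reagent and 0.9 in starting material, and the birch flask faster. On the plateau it says: “Alder extrapolates to roughly 0.55–0.6 M, with a slow tail possible.”
- **What not to touch:** leave the reagent alone. The cedar flask, with half the reagent, still reached 0.4115 M at 110 min against 0.4556 M in the alder flask. Hold the temperature too, since the readings were taken at that one temperature.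

The flask gives orders of 0.25 in reagent and 0.94 in starting material, the birch flask faster, and 81.3 % in the maple flask.

    free catalyst + starting material → catalyst-substrate complex (2.514 L mol⁻¹ min⁻¹)
    catalyst-substrate complex + reagent → target + free catalyst (9.060 L mol⁻¹ min⁻¹)
    free catalyst + target → spent catalyst + target (0.04338 L mol⁻¹ min⁻¹)
    starting material + reagent → target (9.060 × 10⁻⁴ L mol⁻¹ min⁻¹)

The maple flask's 81.3 % is 0.650 M of target, which lies above the forecast and below my 85.4 %. Its count is 163 turnovers at 660 min, fewer than the 171 the ash flask had at 110 min. The ash flask went on past the carried count, reaching 0.400 M of target at 157 min, which is 200 turnovers.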